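**Amounts first.** In both earlier runs the protic impurity came to 0.500 of the electrophile charge, so I wrote the nucleophile as a fraction of that charge too and asked what each flask had left to work with.

common to all: electrophile 0.050 M
- maple: nucleophile 0.088 M; protic impurity 0.025 M; run made earlier
- ash: nucleophile 0.27 M; protic impurity 0.025 M; run made earlier
- spring: nucleophile 0.400 M; protic impurity 0.0250 M; time 15 min
- midnight: nucleophile 0.100 M; protic impurity 0.0250 M; time 15 min
- autumn: nucleophile 0.200 M; protic impurity 0.0250 M; time 15 min

| run | time / min | electrophile / % | target / % |
|---|---|---|---|
| maple | 1.33 | 95.4 | 3.7 |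
| maple | 3.00 | 90.9 | 7.2 |
| maple | 6.00 | 87.2 | 13.1 |
| maple | 15.0 | 69.6 | 22.0 |
| ash | 2.00 | 82.9 | 15.9 |
| ash | 5.00 | 63.3 | 35.1 |
| ash | 10.0 | 39.7 | 49.0 |
| ash | 15.0 | 25.0 | 59.9 |

(scatter of a reading: 1 percentage point)



- part of the electrophile that has reacted at the end, spring
- part of the electrophile that has reacted at the end, midnight
- part of the electrophile that has reacted at the end, autumn
- what raising the concentration of nucleophile from its lowest to its highest value here does to the part of the electrophile that has reacted (changes below 5 percentage points count as none) (it falls / it rises / no change)

**Going logarithmic.** I treated the electrophile as pseudo-first-order within each flask and counted its loss in powers of ten. At 15.0 min, maple had 69.6% left, which is 0.157 decades, and ash had 25.0% left, which is 0.602 decades. That ratio of 3.83 was too large for a nucleophile charge ratio of 3.07.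

**Subtracting the impurity.** I guessed that the impurity took its own amount of nucleophile, which left maple 1.26 and ash 4.90, a ratio of 3.89, close to the ratio of decades.

**Decade rate.** So I defined the decade rate, the decades of electrophile lost per minute for each unit of nucleophile fraction remaining after the impurity's share. It came to 0.00819 min⁻¹ from ash and 0.00833 min⁻¹ from maple. With the ash value I committed to 34.6% reacted at midnight, 62.9% at autumn and 88.0% at spring.

**Reforging one link.** The weak link was that each rate rested on a single reading, so I recomputed ash at 5.00 min and 10.0 min and got 0.00811 min⁻¹ and 0.00819 min⁻¹, and the rate stood.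

**The forecast.** It gave 34% (30% to 39%) at midnight, 63% (58% to 68%) at autumn and 89% (83% to 93%) at spring, and its answer on the trend was: it rises. Its ground was “This fits the protic impurity quenching 0.025 M of nucleophile”. It also allowed for nucleophile consumed during reaction, while my reckoning did not, so our routes differ.

**The flask.** The simulation gave 35.2% at midnight, 62.8% at autumn and 88.2% at spring, so the answer on the trend was: it rises, by 53 percentage points.

    electrophile + target → side product (k = 0.0100 M⁻¹ s⁻¹)
    nucleophile + acid set free ⇌ protonated nucleophile, settled at all times (K = 110 M⁻¹)
    electrophile + nucleophile → acid set free + target (k = 0.00660 M⁻¹ s⁻¹)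
    nucleophile + protic impurity → quenched reagent (k = 0.130 M⁻¹ s⁻¹)

**Next flask.** Read back from midnight's result, the decade rate was 0.00837 min⁻¹, beside the 0.00819 min⁻¹ I had carried from ash. I then took the midnight flask on to 25 min with its amounts unchanged, where 0.00819 min⁻¹ gave 0.307 decades and so 49.3% of the electrophile left. That flask held 50.4% of the electrophile charged.

(The runs were generated by integration with made-up constants; scatter was added.)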